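**Retrosynthetic overview**
- The target is traced back to the sodium salt of a 5,6,3',4'-tetra-O-benzyl 7-sulfate (final hydrogenolysis), and that to a flavone whose only free phenol is O7, unveiled from a methoxymethyl (MOM) ether.
- Ring C is opened to a 2'-hydroxychalcone (iodine/DMSO oxidative cyclisation), which a Claisen–Schmidt disconnection splits into bought 3,4-dibenzyloxybenzaldehyde (ring B) and a ring A acetophenone.
- Ring A is taken back by a retro ring expansion to a 4-hydroxy-4-(1-alkoxyvinyl)cyclobutenone, assembled from dibenzyl squarate and two different alpha-lithiated vinyl ethers.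
- The strategy rests on ring A (C4a, C5, C6, C7, C8, C8a): oxygen on C5, C6, C7 and C8a, hydrogen on C8, the C4 carbonyl carbon on C4a, and a sulfate on O7 alone. In the ring expansion O5 comes from a squarate ester oxygen, O6 and O8a from the two squarate carbonyls and O7 from the MOM vinyl ether, so O7 is distinct from the start.
- Ring order: ring A is built first, ring B arrives as a bought aldehyde, ring C is closed last.

Key step: step 7

Assumption: the target is taken as the free hydrogen sulfate drawn in the SMILES; it is released from its sodium salt only in the last operation and should be handled cold, because aryl hydrogen sulfates hydrolyse under acid.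

**Route**

Step 1
Reactants: 1 squaric acid
Product: 2 3,4-bis(benzyloxy)cyclobut-3-ene-1,2-dione (dibenzyl squarate)
Conditions: BnOH (excess), toluene, reflux, Dean–Stark trap
Reagents that add atoms: benzyl alcohol, OCc1ccccc1
Why: Squaric acid is a strong vinylogous carboxylic acid that should esterify itself with the alcohol once water is removed azeotropically (Fischer-type esterification).

Step 2
Reactants: 2 dibenzyl squarate; 3 ethyl vinyl ether
Product: 6 racemic 2,3-bis(benzyloxy)-4-(1-ethoxyvinyl)-4-hydroxycyclobut-2-en-1-one, via 1-ethoxyvinyllithium 4 (not isolated), via lithium alkoxide 5 (not isolated)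
Conditions: 3, t-BuLi, THF, −78 to 0 °C; then add to 2, THF, −78 °C; cold H2O quench
Reagents that add atoms: none
Why: Alpha-deprotonation of the vinyl ether and 1,2-addition of the resulting vinyllithium to one of the two equivalent squarate carbonyls should stop at the mono-adduct at low temperature, the carbinol centre forming as a racemate (organolithium carbonyl addition).

Step 3
Reactants: 6 racemic 2,3-bis(benzyloxy)-4-(1-ethoxyvinyl)-4-hydroxycyclobut-2-en-1-one
Product: 8 3-(benzyloxy)-4-(1-ethoxyvinyl)cyclobut-3-ene-1,2-dione, via carbinol trifluoroacetate 7 (not isolated)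
Conditions: (CF3CO)2O, pyridine, CH2Cl2, −78 to 0 °C; then aq. NaHCO3
Reagents that add atoms: water, O
Why: Trifluoroacetylation makes the tertiary hydroxyl a leaving group whose ionisation is assisted by the ring enol ether, water then adds at the benzyloxy carbon next to the carbonyl during the bicarbonate quench and benzyl alcohol is expelled (squarate carbinol to cyclobutenedione rearrangement), while pyridine keeps the medium non-acidic for the ethoxyvinyl group.

Step 4
Reactants: 9 2-bromoethanol
Product: 10 1-bromo-2-(methoxymethoxy)ethane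
Conditions: MOMCl, i-Pr2NEt, CH2Cl2, 0 to 20 °C
Reagents that add atoms: chloromethyl methyl ether, COCCl
Why: The primary alcohol should be alkylated by the alpha-chloro ether in the presence of a hindered amine that does not displace the bromide (acetal-type ether formation).

Step 5
Reactants: 10 1-bromo-2-(methoxymethoxy)ethane
Product: 11 (methoxymethoxy)ethene (methoxymethyl vinyl ether)
Conditions: KOtBu, tetraglyme, 20 to 50 °C, product distilled out and redistilled from CaH2
Reagents that add atoms: none
Why: The bulky alkoxide should remove HBr from the 2-alkoxyethyl bromide by E2 elimination rather than substitute, and the volatile vinyl ether leaves the mixture by distillation.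

Step 6
Reactants: 8 3-(benzyloxy)-4-(1-ethoxyvinyl)cyclobut-3-ene-1,2-dione; 11 methoxymethyl vinyl ether
Product: 14 racemic 3-(benzyloxy)-2-(1-ethoxyvinyl)-4-hydroxy-4-[1-(methoxymethoxy)vinyl]cyclobut-2-en-1-one, via 1-(methoxymethoxy)vinyllithium 12 (not isolated), via lithium alkoxide 13 (not isolated)
Conditions: 11, sec-BuLi, THF, −78 °C; then add to 8, THF, −78 °C; cold H2O quench
Reagents that add atoms: none
Why: The alpha-lithiated vinyl ether should add 1,2 to the C2 ketone, which sits next to the benzyloxy-bearing carbon and is the more electrophilic carbonyl, because the C1 carbonyl is deactivated as a vinylogous ester; the carbinol centre forms as a racemate (regioselective organolithium addition to a 3-alkoxycyclobutenedione).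

Step 7
Reactants: 14 racemic 3-(benzyloxy)-2-(1-ethoxyvinyl)-4-hydroxy-4-[1-(methoxymethoxy)vinyl]cyclobut-2-en-1-one
Product: 17 3-(benzyloxy)-2-(1-ethoxyvinyl)-5-(methoxymethoxy)benzene-1,4-diol, via (Z)-dienylketene 15 (not isolated), via cyclohexadienone 16 (not isolated)
Conditions: degassed toluene (dilute), 110 °C, argon; crude solution used directly
Reagents that add atoms: none
Why: Heating should open the C1–C4 bond of the cyclobutenone in a conrotatory four-electron electrocyclic reaction to the (Z)-dienylketene 15, which closes by a six-electron disrotatory electrocyclisation in which the ketene carbon (future C8a) bonds to the CH2 terminus of the methoxymethoxyvinyl group (future C8); enolisation of cyclohexadienone 16 then aromatises ring A. The closest known reaction type is the Moore rearrangement of 4-alkenyl-4-hydroxycyclobutenones derived from squarate esters to hydroquinones. Ring A is the only ring closed, by 6π electrocyclisation of the ketene–diene unit, and it emerges with OH on C8a, the masked acetyl on C4a, the benzyl ether on C5, OH on C6, the MOM ether on C7 and H on C8. No stereocentre is created, since the racemic carbinol carbon of 14 becomes the sp2 carbon C6. The step needs inward rotation of the alkenyl group, which is secured by the strong outward preference of the hydroxyl donor on the same carbon, and the unhindered CH2 terminus should keep ring closure faster than ketene capture or dimerisation. Oxygen is excluded so that the electron-rich hydroquinone is not oxidised to the quinone.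

Step 8
Reactants: 17 3-(benzyloxy)-2-(1-ethoxyvinyl)-5-(methoxymethoxy)benzene-1,4-diol
Product: 18 1-[2-(benzyloxy)-3,6-dihydroxy-4-(methoxymethoxy)phenyl]ethan-1-one
Conditions: 0.5 M aq. HCl, THF, 0 °C, short contact, argon
Reagents that add atoms: water, O
Why: The alpha-aryl enol ether is protonated at its CH2 carbon far faster than the MOM acetal ionises, so brief dilute acid should unmask the methyl ketone selectively (enol ether hydrolysis).

Step 9
Reactants: 18 1-[2-(benzyloxy)-3,6-dihydroxy-4-(methoxymethoxy)phenyl]ethan-1-one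
Product: 19 1-[2,3-bis(benzyloxy)-6-hydroxy-4-(methoxymethoxy)phenyl]ethan-1-one
Conditions: BnBr (1 equiv), K2CO3, degassed DMF, 20 °C, argon
Reagents that add atoms: benzyl bromide, BrCc1ccccc1
Why: The hydroxyl ortho to the acetyl group is tied up in a hydrogen bond to the carbonyl and is poorly nucleophilic, so one equivalent of benzyl bromide should alkylate the other, non-chelated hydroxyl (chelation-controlled Williamson etherification).

Step 10
Reactants: 19 1-[2,3-bis(benzyloxy)-6-hydroxy-4-(methoxymethoxy)phenyl]ethan-1-one; 20 3,4-bis(benzyloxy)benzaldehyde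
Product: 22 (2E)-3-[3,4-bis(benzyloxy)phenyl]-1-[2,3-bis(benzyloxy)-6-hydroxy-4-(methoxymethoxy)phenyl]prop-2-en-1-one, via aldol adduct 21 (not isolated)
Conditions: KOH, EtOH/THF, 20 °C, argon
Reagents that add atoms: none
Why: The methyl ketone enolate should add to the non-enolisable aldehyde and the aldol lose water by an E1cB pathway to the conjugated E-enone, with all ether groups stable to base (Claisen–Schmidt condensation).

Step 11
Reactants: 22 (2E)-3-[3,4-bis(benzyloxy)phenyl]-1-[2,3-bis(benzyloxy)-6-hydroxy-4-(methoxymethoxy)phenyl]prop-2-en-1-one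
Product: 25 5,6-bis(benzyloxy)-2-[3,4-bis(benzyloxy)phenyl]-7-(methoxymethoxy)-4H-chromen-4-one, via flavanone 23 (not isolated), via 3-iodoflavanone 24 (not isolated)
Conditions: iodine (I2, catalytic), DMSO, 130 °C
Reagents that add atoms: none
Why: Oxa-Michael closure of the chelated phenol onto the enone, alpha-iodination and loss of HI should give the flavone while DMSO reoxidises HI to iodine (iodine-catalysed oxidative cyclisation of a 2'-hydroxychalcone); any material that loses its MOM group here is carried into the next step, where both forms converge.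

Step 12
Reactants: 25 5,6-bis(benzyloxy)-2-[3,4-bis(benzyloxy)phenyl]-7-(methoxymethoxy)-4H-chromen-4-one
Product: 26 5,6-bis(benzyloxy)-2-[3,4-bis(benzyloxy)phenyl]-7-hydroxy-4H-chromen-4-one
Conditions: HCl (3 M in MeOH), THF, 40 °C
Reagents that add atoms: none
Why: The MOM acetal should be exchanged onto methanol under acid that leaves benzyl aryl ethers in place (acetal cleavage), and partial loss of the C5 benzyl group would be tolerable because a C5 hydroxyl is hydrogen-bonded to the C4 carbonyl and unreactive towards sulfation.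

Step 13
Reactants: 26 5,6-bis(benzyloxy)-2-[3,4-bis(benzyloxy)phenyl]-7-hydroxy-4H-chromen-4-one
Product: 28 sodium 5,6-bis(benzyloxy)-2-[3,4-bis(benzyloxy)phenyl]-4-oxo-4H-chromen-7-yl sulfate, via pyridinium sulfate 27 (not isolated)
Conditions: SO3·pyridine, pyridine, 50 °C; then aq. NaHCO3; Sephadex LH-20 or C18 chromatography
Reagents that add atoms: sulfur trioxide–pyridine complex, O=S(=O)([O-])[n+]1ccccc1; sodium hydrogen carbonate, [Na+].OC([O-])=O
Why: The C7 hydroxyl is the only free phenol, so sulfur trioxide transfer from the pyridine complex should give a single aryl sulfate monoester, isolated as its stable sodium salt (phenol O-sulfation).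

Step 14
Reactants: 28 sodium 5,6-bis(benzyloxy)-2-[3,4-bis(benzyloxy)phenyl]-4-oxo-4H-chromen-7-yl sulfate
Product: 30 6-hydroxyluteolin 7-sulfate (2-(3,4-dihydroxyphenyl)-5,6-dihydroxy-4-oxo-4H-chromen-7-yl hydrogen sulfate), via sodium 6-hydroxyluteolin 7-sulfate 29 (not isolated)
Conditions: H2 (1 atm), 10% Pd/C, MeOH/THF, 20 °C, uptake monitored; filter under argon; strongly acidic sulfonated polystyrene resin (H+ form), H2O/MeOH, 0 °C; freeze-dry
Reagents that add atoms: none
Why: The four benzyl aryl ethers should be cleaved over palladium under neutral conditions that leave the aryl sulfate anion and the C2–C3 double bond intact, and the acidic resin then exchanges sodium for a proton (catalytic hydrogenolysis followed by cation exchange).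

**Compound list**
1 | squaric acid (3,4-dihydroxycyclobut-3-ene-1,2-dione) | O=C1C(O)=C(O)C1=O | starting material
2 | 3,4-bis(benzyloxy)cyclobut-3-ene-1,2-dione (dibenzyl squarate) | O=C1C(=O)C(OCc2ccccc2)=C1OCc1ccccc1 | intermediate
3 | ethyl vinyl ether | C=COCC | starting material
4 | 1-ethoxyvinyllithium | [Li]C(=C)OCC | intermediate
5 | lithium alkoxide of racemic 2,3-bis(benzyloxy)-4-(1-ethoxyvinyl)-4-hydroxycyclobut-2-en-1-one | [Li]OC1(C(=C)OCC)C(OCc2ccccc2)=C(OCc2ccccc2)C1=O | intermediate
6 | racemic 2,3-bis(benzyloxy)-4-(1-ethoxyvinyl)-4-hydroxycyclobut-2-en-1-one | C=C(OCC)C1(O)C(OCc2ccccc2)=C(OCc2ccccc2)C1=O | intermediate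
7 | racemic 2,3-bis(benzyloxy)-1-(1-ethoxyvinyl)-4-oxocyclobut-2-en-1-yl trifluoroacetate | C=C(OCC)C1(OC(=O)C(F)(F)F)C(OCc2ccccc2)=C(OCc2ccccc2)C1=O | intermediate
8 | 3-(benzyloxy)-4-(1-ethoxyvinyl)cyclobut-3-ene-1,2-dione | C=C(OCC)C1=C(OCc2ccccc2)C(=O)C1=O | intermediate
9 | 2-bromoethanol | OCCBr | starting material
10 | 1-bromo-2-(methoxymethoxy)ethane | COCOCCBr | intermediate
11 | (methoxymethoxy)ethene (methoxymethyl vinyl ether) | C=COCOC | intermediate
12 | 1-(methoxymethoxy)vinyllithium | [Li]C(=C)OCOC | intermediate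
13 | lithium alkoxide of racemic 3-(benzyloxy)-2-(1-ethoxyvinyl)-4-hydroxy-4-[1-(methoxymethoxy)vinyl]cyclobut-2-en-1-one | [Li]OC1(C(=C)OCOC)C(OCc2ccccc2)=C(C(=C)OCC)C1=O | intermediate
14 | racemic 3-(benzyloxy)-2-(1-ethoxyvinyl)-4-hydroxy-4-[1-(methoxymethoxy)vinyl]cyclobut-2-en-1-one | C=C(OCC)C1=C(OCc2ccccc2)C(O)(C(=C)OCOC)C1=O | intermediate
15 | (3Z)-3-(benzyloxy)-2-(1-ethoxyvinyl)-4-hydroxy-5-(methoxymethoxy)hexa-1,3,5-trien-1-one (dienylketene) | O=C=C(C(=C)OCC)/C(OCc1ccccc1)=C(/O)C(=C)OCOC | intermediate
16 | 3-(benzyloxy)-2-(1-ethoxyvinyl)-4-hydroxy-5-(methoxymethoxy)cyclohexa-2,4-dien-1-one | C=C(OCC)C1=C(OCc2ccccc2)C(O)=C(OCOC)CC1=O | intermediate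
17 | 3-(benzyloxy)-2-(1-ethoxyvinyl)-5-(methoxymethoxy)benzene-1,4-diol | C=C(OCC)c1c(O)cc(OCOC)c(O)c1OCc1ccccc1 | intermediate
18 | 1-[2-(benzyloxy)-3,6-dihydroxy-4-(methoxymethoxy)phenyl]ethan-1-one | CC(=O)c1c(O)cc(OCOC)c(O)c1OCc1ccccc1 | intermediate
19 | 1-[2,3-bis(benzyloxy)-6-hydroxy-4-(methoxymethoxy)phenyl]ethan-1-one | CC(=O)c1c(O)cc(OCOC)c(OCc2ccccc2)c1OCc1ccccc1 | intermediate
20 | 3,4-bis(benzyloxy)benzaldehyde | O=Cc1ccc(OCc2ccccc2)c(OCc2ccccc2)c1 | starting material
21 | racemic 3-[3,4-bis(benzyloxy)phenyl]-1-[2,3-bis(benzyloxy)-6-hydroxy-4-(methoxymethoxy)phenyl]-3-hydroxypropan-1-one | O=C(CC(O)c1ccc(OCc2ccccc2)c(OCc2ccccc2)c1)c1c(O)cc(OCOC)c(OCc2ccccc2)c1OCc1ccccc1 | intermediate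
22 | (2E)-3-[3,4-bis(benzyloxy)phenyl]-1-[2,3-bis(benzyloxy)-6-hydroxy-4-(methoxymethoxy)phenyl]prop-2-en-1-one | O=C(/C=C/c1ccc(OCc2ccccc2)c(OCc2ccccc2)c1)c1c(O)cc(OCOC)c(OCc2ccccc2)c1OCc1ccccc1 | intermediate
23 | racemic 5,6-bis(benzyloxy)-2-[3,4-bis(benzyloxy)phenyl]-7-(methoxymethoxy)chroman-4-one | O=C1CC(c2ccc(OCc3ccccc3)c(OCc3ccccc3)c2)Oc2cc(OCOC)c(OCc3ccccc3)c(OCc3ccccc3)c12 | intermediate
24 | 5,6-bis(benzyloxy)-2-[3,4-bis(benzyloxy)phenyl]-3-iodo-7-(methoxymethoxy)chroman-4-one (racemic, mixture of cis and trans isomers) | O=C1C(I)C(c2ccc(OCc3ccccc3)c(OCc3ccccc3)c2)Oc2cc(OCOC)c(OCc3ccccc3)c(OCc3ccccc3)c12 | intermediate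
25 | 5,6-bis(benzyloxy)-2-[3,4-bis(benzyloxy)phenyl]-7-(methoxymethoxy)-4H-chromen-4-one | O=c1cc(-c2ccc(OCc3ccccc3)c(OCc3ccccc3)c2)oc2cc(OCOC)c(OCc3ccccc3)c(OCc3ccccc3)c12 | intermediate
26 | 5,6-bis(benzyloxy)-2-[3,4-bis(benzyloxy)phenyl]-7-hydroxy-4H-chromen-4-one | O=c1cc(-c2ccc(OCc3ccccc3)c(OCc3ccccc3)c2)oc2cc(O)c(OCc3ccccc3)c(OCc3ccccc3)c12 | intermediate
27 | pyridinium 5,6-bis(benzyloxy)-2-[3,4-bis(benzyloxy)phenyl]-4-oxo-4H-chromen-7-yl sulfate | O=c1cc(-c2ccc(OCc3ccccc3)c(OCc3ccccc3)c2)oc2cc(OS(=O)(=O)[O-])c(OCc3ccccc3)c(OCc3ccccc3)c12.c1cc[nH+]cc1 | intermediate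
28 | sodium 5,6-bis(benzyloxy)-2-[3,4-bis(benzyloxy)phenyl]-4-oxo-4H-chromen-7-yl sulfate | O=c1cc(-c2ccc(OCc3ccccc3)c(OCc3ccccc3)c2)oc2cc(OS(=O)(=O)[O-])c(OCc3ccccc3)c(OCc3ccccc3)c12.[Na+] | intermediate
29 | sodium 2-(3,4-dihydroxyphenyl)-5,6-dihydroxy-4-oxo-4H-chromen-7-yl sulfate | O=c1cc(-c2ccc(O)c(O)c2)oc2cc(OS(=O)(=O)[O-])c(O)c(O)c12.[Na+] | intermediate
30 | 6-hydroxyluteolin 7-sulfate | O=c1cc(-c2ccc(O)c(O)c2)oc2cc(OS(=O)(=O)O)c(O)c(O)c12 | target

**Step count and risks**

Total step count: 14. Longest linear sequence: 12 steps (steps 1–3 and 6–14 from squaric acid); the vinyl ether branch (steps 4–5) joins at step 6.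

Steps most likely to fail:

1. Step 7. The dienylketene may be captured by the free tertiary hydroxyl if some of it rotates inward, or the hydroxyketone may fragment before it opens, so that ring A does not close cleanly. The fallback sets out from dione 8 and caps the carbinol oxygen before heating. The addition of vinyllithium 12 is repeated, but alkoxide 13 is quenched with Me3SiCl at −78 to 0 °C to give racemic 3-(benzyloxy)-2-(1-ethoxyvinyl)-4-[1-(methoxymethoxy)vinyl]-4-(trimethylsilyloxy)cyclobut-2-en-1-one F3. Thermolysis of this silyl ether in degassed toluene at 110 °C should then give 3-(benzyloxy)-2-(1-ethoxyvinyl)-5-(methoxymethoxy)-4-(trimethylsilyloxy)phenol F4, in which no free hydroxyl was available to intercept the ketene. The dilute acid treatment of step 8 cleaves the aryl silyl ether together with the enol ether, and the route is rejoined at acetophenone 18.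

2. Step 3. The ethoxyvinyl group may be protonated or the electron-rich alkoxydiene may polymerise while the trifluoroacetate ionises, eroding the dione. The fallback sets out from squaric acid 1 and avoids any acidic or cationic stage. Oxalyl chloride with catalytic DMF in CH2Cl2 should give 3,4-dichlorocyclobut-3-ene-1,2-dione F1. One equivalent of benzyl alcohol at 0 °C then gives 3-(benzyloxy)-4-chlorocyclobut-3-ene-1,2-dione F2. Stille coupling of this vinylogous acid chloride with tributyl(1-ethoxyvinyl)stannane, using PdCl2(PPh3)2 and CuI (copper iodide) as catalysts in dioxane at 20 to 50 °C, delivers dione 8, where the route is rejoined.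

3. Step 9. Alkylation may also occur at the chelated phenol, or the hydroquinone may be oxidised by traces of air under base, giving mixtures. The fallback sets out from carbinol 14 and places the benzyl group on the future O6 before ring A exists. Benzylation of the tertiary hydroxyl with BnBr, Ag2O and K2CO3 in acetonitrile at 20 °C in the dark should give racemic 3,4-bis(benzyloxy)-2-(1-ethoxyvinyl)-4-[1-(methoxymethoxy)vinyl]cyclobut-2-en-1-one F5. Thermolysis in degassed toluene at 110 °C (the alkoxy group also rotates outward) then gives 3,4-bis(benzyloxy)-2-(1-ethoxyvinyl)-5-(methoxymethoxy)phenol F6, whose only free hydroxyl is the one needed for chelation. Brief dilute aqueous HCl in THF at 0 °C hydrolyses the enol ether and the route is rejoined at acetophenone 19, with no free hydroquinone handled.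

**Further compounds**
F1 | step 3 | 3,4-dichlorocyclobut-3-ene-1,2-dione | O=C1C(=O)C(Cl)=C1Cl
F2 | step 3 | 3-(benzyloxy)-4-chlorocyclobut-3-ene-1,2-dione | O=C1C(=O)C(OCc2ccccc2)=C1Cl
F3 | step 7 | racemic 3-(benzyloxy)-2-(1-ethoxyvinyl)-4-[1-(methoxymethoxy)vinyl]-4-(trimethylsilyloxy)cyclobut-2-en-1-one | C=C(OCC)C1=C(OCc2ccccc2)C(O[Si](C)(C)C)(C(=C)OCOC)C1=O
F4 | step 7 | 3-(benzyloxy)-2-(1-ethoxyvinyl)-5-(methoxymethoxy)-4-(trimethylsilyloxy)phenol | C=C(OCC)c1c(O)cc(OCOC)c(O[Si](C)(C)C)c1OCc1ccccc1
F5 | step 9 | racemic 3,4-bis(benzyloxy)-2-(1-ethoxyvinyl)-4-[1-(methoxymethoxy)vinyl]cyclobut-2-en-1-one | C=C(OCC)C1=C(OCc2ccccc2)C(OCc2ccccc2)(C(=C)OCOC)C1=O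
F6 | step 9 | 3,4-bis(benzyloxy)-2-(1-ethoxyvinyl)-5-(methoxymethoxy)phenol | C=C(OCC)c1c(O)cc(OCOC)c(OCc2ccccc2)c1OCc1ccccc1
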